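The core is numbered as a 1,2-dihydronaphthalene: C1 carries the aryl group, C2 and C3 the aroyl groups, C4 is the vinylic CH, ring A is C4a–C8a. Ring A meets the carbocycle only through the neighbouring atoms C4a and C8a, and its C8 methoxy group flanks C8a, so ring A enters whole as a 3-methoxyaryne. One Diels–Alder reaction with an acyclic 2-silyloxydiene (C1=C2–C3=C4, from a Knoevenagel adduct) forms C4–C4a and C8a–C1 and closes the carbocycle. Carbonylative coupling then exchanges the C3 oxygen for the second aroyl group, kinetic protonation of the dienolate sets the cis C1/C2 relation, and resolution gives the (1R,2R) series.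

Key step: step 9

Remark: the two stereodescriptors of the target read as (1R,2R), which places the C1 aryl group and the C2 aroyl group cis on the ring. The route is built for this less stable isomer.

Step 1
Reactants: 1 2,3,4-trihydroxybenzaldehyde
Product: 2 3,4-bis(benzyloxy)-2-hydroxybenzaldehyde
Conditions: BnBr (2.1 equiv), K2CO3 (2.2 equiv), DMF, 0 °C to rt
Reagents that add atoms: benzyl bromide, BrCc1ccccc1
Why: Williamson etherification: the C2 hydroxyl group is locked in a hydrogen bond to the aldehyde and is the least nucleophilic of the three, so two equivalents of benzyl bromide should alkylate only O3 and O4.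

Step 2
Reactants: 2 3,4-bis(benzyloxy)-2-hydroxybenzaldehyde
Product: 3 3,4-bis(benzyloxy)-2-methoxybenzaldehyde
Conditions: MeI (3 equiv), K2CO3, DMF, 40 °C
Reagents that add atoms: iodomethane, CI
Why: Williamson methylation of the remaining chelated phenol with an excess of the small electrophile installs the methoxy group found in both trioxygenated rings of the target.

Step 3
Reactants: 3 3,4-bis(benzyloxy)-2-methoxybenzaldehyde
Product: 5 3,4-bis(benzyloxy)-2-methoxyphenol, via aryl formate 4 (not isolated)
Conditions: mCPBA, CH2Cl2, 0 °C to rt; then K2CO3 (cat.), MeOH, 0 °C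
Reagents that add atoms: 3-chloroperoxybenzoic acid, OOC(=O)c1cccc(Cl)c1
Why: Baeyer–Villiger oxidation (Dakin type): the electron-rich aryl group migrates in preference to hydride to give formate 4, which mild methanolysis cleaves to the phenol whose oxygen marks the future C8a.

Step 4
Reactants: 5 3,4-bis(benzyloxy)-2-methoxyphenol
Product: 6 3,4-bis(benzyloxy)-6-bromo-2-methoxyphenol
Conditions: NBS (1.0 equiv), CH2Cl2, −78 to −20 °C
Reagents that add atoms: N-bromosuccinimide, BrN1C(=O)CCC1=O
Why: Electrophilic aromatic bromination: the free hydroxyl group is the strongest director, its para position is occupied and only one ortho position is open, so bromine should enter at C6, the future C4a.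

Step 5
Reactants: 6 3,4-bis(benzyloxy)-6-bromo-2-methoxyphenol
Product: 9 3,4-bis(benzyloxy)-2-methoxy-6-(trimethylsilyl)phenyl trifluoromethanesulfonate, via aryl silyl ether 7 (not isolated), via lithium silylphenolate 8 (not isolated)
Conditions: (Me3Si)2NH, THF, 65 °C, evaporate; n-BuLi, THF, −78 °C; Tf2O, −78 °C to rt
Reagents that add atoms: hexamethyldisilazane, C[Si](C)(C)N[Si](C)(C)C; trifluoromethanesulfonic anhydride, O=S(=O)(OS(=O)(=O)C(F)(F)F)C(F)(F)F
Why: Standard route to ortho-silylaryl triflates: O-silylation, bromine–lithium exchange, retro-Brook 1,3-shift of silicon from oxygen to carbon and trapping of phenolate 8 with triflic anhydride place SiMe3 on the future C4a and OTf on the future C8a.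

Step 6
Reactants: 10 1-[4-(benzyloxy)phenyl]ethanone
Product: 11 1-[4-(benzyloxy)phenyl]butane-1,3-dione
Conditions: NaH (2.2 equiv), EtOAc (3 equiv), THF, 0 °C to reflux; then 1 M HCl
Reagents that add atoms: ethyl acetate, CCOC(C)=O
Why: Crossed Claisen condensation of the ketone enolate with ethyl acetate, driven by deprotonation of the 1,3-diketone that forms.

Step 7
Reactants: 3 3,4-bis(benzyloxy)-2-methoxybenzaldehyde, 11 1-[4-(benzyloxy)phenyl]butane-1,3-dione
Product: 12 (Z)-1-[4-(benzyloxy)phenyl]-2-[3,4-bis(benzyloxy)-2-methoxybenzylidene]butane-1,3-dione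
Conditions: piperidine (cat.), AcOH (cat.), 4 Å molecular sieves, toluene, rt to 50 °C
Reagents that add atoms: none
Why: Knoevenagel condensation: the product should be mainly the Z isomer, in which the small acetyl group stays coplanar with the alkene opposite the aryl group and the bulkier aroyl group twists beside it, and this places the aryl group outward on the later diene.

Step 8
Reactants: 12 (Z)-1-[4-(benzyloxy)phenyl]-2-[3,4-bis(benzyloxy)-2-methoxybenzylidene]butane-1,3-dione
Product: 13 (Z)-1-[4-(benzyloxy)phenyl]-2-[3,4-bis(benzyloxy)-2-methoxybenzylidene]-3-[(tert-butyldimethylsilyl)oxy]but-3-en-1-one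
Conditions: TBSOTf, Et3N, CH2Cl2, 0 °C
Reagents that add atoms: tert-butyldimethylsilyl trifluoromethanesulfonate, CC(C)(C)[Si](C)(C)OS(=O)(=O)C(F)(F)F
Why: Soft enolisation: the acetyl CH3 group is the only enolisable position of 12, so silyl triflate and amine should give the cross-conjugated 2-silyloxydiene with the alkene geometry unchanged.

Step 9
Reactants: 9 3,4-bis(benzyloxy)-2-methoxy-6-(trimethylsilyl)phenyl trifluoromethanesulfonate, 13 (Z)-1-[4-(benzyloxy)phenyl]-2-[3,4-bis(benzyloxy)-2-methoxybenzylidene]-3-[(tert-butyldimethylsilyl)oxy]but-3-en-1-one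
Product: 16 racemic {6,7-bis(benzyloxy)-1-[3,4-bis(benzyloxy)-2-methoxyphenyl]-3-hydroxy-8-methoxy-1,4-dihydronaphthalen-2-yl}[4-(benzyloxy)phenyl]methanone (enol form of the 1,3-diketone), via aryne 14 (not isolated), via silyl enol ether cycloadduct 15 (not isolated)
Conditions: 9 (1.5 equiv), CsF (4 equiv), MeCN/toluene 1:1, rt, argon; then 1 M HCl, THF, 0 °C
Reagents that add atoms: none
Why: Fluoride removes the SiMe3 group of 9 and triflate leaves, so aryne 14 is released slowly in the presence of diene 13 and the two combine in an aryne Diels–Alder reaction of a 2-silyloxy-1,3-diene, the closest known reaction type, here strongly asynchronous and at its polar limit an arylation of the enol silane followed by Michael closure. The methoxy group beside the triple bond withdraws electrons through the sigma frame and distorts 14, so that the remote carbon next to C5–H (future C4a) is the more linear and electrophilic one and negative charge is best placed on the carbon next to C–OMe (future C8a). The CH2 terminus C4 of 13 is the enol silane carbon with the largest HOMO coefficient, reinforced by the donor aryl group at C1, so C4 bonds to C4a and C8a then bonds to C1, the beta carbon of the aroyl enone and a benzylic cation position. The single new ring, the six-membered carbocycle, closes suprafacially as a (4+2) cycloaddition, or as a 6-endo-trig conjugate addition if the process is stepwise. C1 is the only new stereocentre and, since both partners are achiral, no element controls its face: 16 is racemic, the absolute configuration is selected in step 13 and C2 is set in step 12. The step needs (4+2) rather than (2+2) or ene reactivity and one orientation of the unsymmetrical aryne, which the Z geometry of 13 (aryl group outward, s-cis form accessible), the matched polarity of both partners and the slow release of 14 should secure.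

Step 10
Reactants: 16 racemic {6,7-bis(benzyloxy)-1-[3,4-bis(benzyloxy)-2-methoxyphenyl]-3-hydroxy-8-methoxy-1,4-dihydronaphthalen-2-yl}[4-(benzyloxy)phenyl]methanone
Product: 17 racemic 3-[4-(benzyloxy)benzoyl]-6,7-bis(benzyloxy)-4-[3,4-bis(benzyloxy)-2-methoxyphenyl]-5-methoxy-1,4-dihydronaphthalen-2-yl trifluoromethanesulfonate (triflate on C3 of the core numbering)
Conditions: Tf2O, i-Pr2NEt, CH2Cl2, −78 °C
Reagents that add atoms: trifluoromethanesulfonic anhydride, O=S(=O)(OS(=O)(=O)C(F)(F)F)C(F)(F)F
Why: O-Sulfonylation of the 1,3-diketone: the ring oxygen should react because this keeps the aroyl carbonyl group conjugated with its electron-rich ring and the new alkene endocyclic, which gives an activated vinyl triflate at C3.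

Step 11
Reactants: 17 racemic C3 vinyl triflate, 18 [4-(benzyloxy)phenyl]boronic acid
Product: 19 racemic {6,7-bis(benzyloxy)-1-[3,4-bis(benzyloxy)-2-methoxyphenyl]-8-methoxy-1,4-dihydronaphthalene-2,3-diyl}bis{[4-(benzyloxy)phenyl]methanone}
Conditions: PdCl2(dppf) (5 mol %), CO (1 atm), K2CO3, anisole, 80 °C, degassed
Reagents that add atoms: carbon monoxide, [C-]#[O+]
Why: Carbonylative Suzuki–Miyaura coupling: oxidative addition of zerovalent palladium to the acyl-activated vinyl triflate, CO insertion, transmetalation and reductive elimination replace the C3 oxygen by the second aroyl group.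

Step 12
Reactants: 19 racemic 2,3-diaroyl-1,4-dihydronaphthalene
Product: 21 racemic cis-{6,7-bis(benzyloxy)-1-[3,4-bis(benzyloxy)-2-methoxyphenyl]-8-methoxy-1,2-dihydronaphthalene-2,3-diyl}bis{[4-(benzyloxy)phenyl]methanone} (1R,2R plus 1S,2S), via potassium dienolate 20 (not isolated)
Conditions: KN(SiMe3)2 (1.1 equiv), THF, −78 °C, argon; then AcOH (excess) in THF, −78 °C
Reagents that add atoms: none
Why: Deconjugative protonation of an extended enolate, a known reaction type for 1-aryl-2-acyl tetralin enolates: the hindered base removes an axial C4 proton (the C1–H bond lies near the ring plane and is shielded by two ortho-methoxyaryl units), and the dienolate is protonated kinetically at its alpha carbon C2 from the face opposite the C1 aryl group, which puts C2–H cis to C1–H and so the aroyl group cis to the aryl group.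

Step 13
Reactants: 21 racemic cis-2,3-diaroyl-1,2-dihydronaphthalene
Product: 22 {(1R,2R)-6,7-bis(benzyloxy)-1-[3,4-bis(benzyloxy)-2-methoxyphenyl]-8-methoxy-1,2-dihydronaphthalene-2,3-diyl}bis{[4-(benzyloxy)phenyl]methanone}
Conditions: preparative SFC, amylose tris(3,5-dimethylphenylcarbamate) on silica, CO2/i-PrOH without amine additive, 35 °C
Reagents that add atoms: none
Why: Chromatographic resolution on a chiral stationary phase separates the two enantiomers under neutral conditions that touch neither C1 nor C2, and the (1R,2R) fraction is to be assigned by X-ray or ECD analysis.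

Step 14
Reactants: 22 (1R,2R)-hexabenzyl ether
Product: 23 [(1R,2R)-1-(3,4-dihydroxy-2-methoxyphenyl)-6,7-dihydroxy-8-methoxy-1,2-dihydronaphthalene-2,3-diyl]bis[(4-hydroxyphenyl)methanone] (CNP0335881.1)
Conditions: BCl3 (1 M in CH2Cl2, 12 equiv), C6HMe5 (20 equiv), CH2Cl2, −78 °C; then MeOH, −78 to 0 °C, argon
Reagents that add atoms: none
Why: Lewis acid debenzylation with a cation scavenger: BCl3 ionises the six aryl benzyl ethers at low temperature, pentamethylbenzene takes up the benzyl cations by Friedel–Crafts alkylation, and the alkene, the ketones, the two methyl ethers and the epimerisable C2 centre should remain untouched.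

Compound list
1 | 2,3,4-trihydroxybenzaldehyde | O=Cc1ccc(O)c(O)c1O | starting material
2 | 3,4-bis(benzyloxy)-2-hydroxybenzaldehyde | O=Cc1ccc(OCc2ccccc2)c(OCc2ccccc2)c1O | intermediate
3 | 3,4-bis(benzyloxy)-2-methoxybenzaldehyde | COc1c(C=O)ccc(OCc2ccccc2)c1OCc1ccccc1 | intermediate
4 | 3,4-bis(benzyloxy)-2-methoxyphenyl formate | COc1c(OC=O)ccc(OCc2ccccc2)c1OCc1ccccc1 | intermediate
5 | 3,4-bis(benzyloxy)-2-methoxyphenol | COc1c(O)ccc(OCc2ccccc2)c1OCc1ccccc1 | intermediate
6 | 3,4-bis(benzyloxy)-6-bromo-2-methoxyphenol | COc1c(O)c(Br)cc(OCc2ccccc2)c1OCc1ccccc1 | intermediate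
7 | [3,4-bis(benzyloxy)-6-bromo-2-methoxyphenoxy]trimethylsilane | COc1c(O[Si](C)(C)C)c(Br)cc(OCc2ccccc2)c1OCc1ccccc1 | intermediate
8 | lithium 3,4-bis(benzyloxy)-2-methoxy-6-(trimethylsilyl)phenolate | [Li+].COc1c([O-])c([Si](C)(C)C)cc(OCc2ccccc2)c1OCc1ccccc1 | intermediate
9 | 3,4-bis(benzyloxy)-2-methoxy-6-(trimethylsilyl)phenyl trifluoromethanesulfonate | COc1c(OS(=O)(=O)C(F)(F)F)c([Si](C)(C)C)cc(OCc2ccccc2)c1OCc1ccccc1 | intermediate
10 | 1-[4-(benzyloxy)phenyl]ethanone | CC(=O)c1ccc(OCc2ccccc2)cc1 | starting material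
11 | 1-[4-(benzyloxy)phenyl]butane-1,3-dione | CC(=O)CC(=O)c1ccc(OCc2ccccc2)cc1 | intermediate
12 | (Z)-1-[4-(benzyloxy)phenyl]-2-[3,4-bis(benzyloxy)-2-methoxybenzylidene]butane-1,3-dione | CC(=O)/C(C(=O)c1ccc(OCc2ccccc2)cc1)=C/c1ccc(OCc2ccccc2)c(OCc2ccccc2)c1OC | intermediate
13 | (Z)-1-[4-(benzyloxy)phenyl]-2-[3,4-bis(benzyloxy)-2-methoxybenzylidene]-3-[(tert-butyldimethylsilyl)oxy]but-3-en-1-one | C=C(O[Si](C)(C)C(C)(C)C)/C(C(=O)c1ccc(OCc2ccccc2)cc1)=C/c1ccc(OCc2ccccc2)c(OCc2ccccc2)c1OC | intermediate
14 | 4,5-bis(benzyloxy)-3-methoxy-1,2-didehydrobenzene (aryne) | COC1=C(OCc2ccccc2)C(OCc2ccccc2)=CC#C1 | intermediate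
15 | racemic {6,7-bis(benzyloxy)-1-[3,4-bis(benzyloxy)-2-methoxyphenyl]-3-[(tert-butyldimethylsilyl)oxy]-8-methoxy-1,4-dihydronaphthalen-2-yl}[4-(benzyloxy)phenyl]methanone | COc1c(OCc2ccccc2)c(OCc2ccccc2)cc2c1C(c1ccc(OCc3ccccc3)c(OCc3ccccc3)c1OC)C(C(=O)c1ccc(OCc3ccccc3)cc1)=C(O[Si](C)(C)C(C)(C)C)C2 | intermediate
16 | racemic {6,7-bis(benzyloxy)-1-[3,4-bis(benzyloxy)-2-methoxyphenyl]-3-hydroxy-8-methoxy-1,4-dihydronaphthalen-2-yl}[4-(benzyloxy)phenyl]methanone (enol form) | COc1c(OCc2ccccc2)c(OCc2ccccc2)cc2c1C(c1ccc(OCc3ccccc3)c(OCc3ccccc3)c1OC)C(C(=O)c1ccc(OCc3ccccc3)cc1)=C(O)C2 | intermediate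
17 | racemic C3 vinyl triflate of 16 | COc1c(OCc2ccccc2)c(OCc2ccccc2)cc2c1C(c1ccc(OCc3ccccc3)c(OCc3ccccc3)c1OC)C(C(=O)c1ccc(OCc3ccccc3)cc1)=C(OS(=O)(=O)C(F)(F)F)C2 | intermediate
18 | [4-(benzyloxy)phenyl]boronic acid | OB(O)c1ccc(OCc2ccccc2)cc1 | starting material
19 | racemic {6,7-bis(benzyloxy)-1-[3,4-bis(benzyloxy)-2-methoxyphenyl]-8-methoxy-1,4-dihydronaphthalene-2,3-diyl}bis{[4-(benzyloxy)phenyl]methanone} | COc1c(OCc2ccccc2)c(OCc2ccccc2)cc2c1C(c1ccc(OCc3ccccc3)c(OCc3ccccc3)c1OC)C(C(=O)c1ccc(OCc3ccccc3)cc1)=C(C(=O)c1ccc(OCc3ccccc3)cc1)C2 | intermediate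
20 | potassium dienolate of 19 (exocyclic enolate at C2, C3=C4 alkene) | COc1c(OCc2ccccc2)c(OCc2ccccc2)cc2c1C(c1ccc(OCc3ccccc3)c(OCc3ccccc3)c1OC)C(=C([O-])c1ccc(OCc3ccccc3)cc1)C(C(=O)c1ccc(OCc3ccccc3)cc1)=C2.[K+] | intermediate
21 | racemic cis-{6,7-bis(benzyloxy)-1-[3,4-bis(benzyloxy)-2-methoxyphenyl]-8-methoxy-1,2-dihydronaphthalene-2,3-diyl}bis{[4-(benzyloxy)phenyl]methanone} (both enantiomers written) | COc1c([C@@H]2c3c(cc(OCc4ccccc4)c(OCc4ccccc4)c3OC)C=C(C(=O)c3ccc(OCc4ccccc4)cc3)[C@@H]2C(=O)c2ccc(OCc4ccccc4)cc2)ccc(OCc2ccccc2)c1OCc1ccccc1.COc1c([C@H]2c3c(cc(OCc4ccccc4)c(OCc4ccccc4)c3OC)C=C(C(=O)c3ccc(OCc4ccccc4)cc3)[C@H]2C(=O)c2ccc(OCc4ccccc4)cc2)ccc(OCc2ccccc2)c1OCc1ccccc1 | intermediate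
22 | (1R,2R)-hexabenzyl ether of the target | COc1c([C@@H]2c3c(cc(OCc4ccccc4)c(OCc4ccccc4)c3OC)C=C(C(=O)c3ccc(OCc4ccccc4)cc3)[C@@H]2C(=O)c2ccc(OCc4ccccc4)cc2)ccc(OCc2ccccc2)c1OCc1ccccc1 | intermediate
23 | [(1R,2R)-1-(3,4-dihydroxy-2-methoxyphenyl)-6,7-dihydroxy-8-methoxy-1,2-dihydronaphthalene-2,3-diyl]bis[(4-hydroxyphenyl)methanone] | COc1c([C@@H]2c3c(cc(O)c(O)c3OC)C=C(C(=O)c3ccc(O)cc3)[C@@H]2C(=O)c2ccc(O)cc2)ccc(O)c1O | target

Total step count: 14. Longest linear sequence: 11 steps (steps 1 to 5 and 9 to 14).

Steps most likely to fail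

Risk 1, step 9. The aryne may close on the enol ether carbon C3 in a (2+2) sense. Fluoride may strip the silyl group from the diene before the aryne arrives, so that the free dienolate condenses with itself. The crowded bond next to the methoxy group may also form too slowly. The fallback sets out from 6 and 13 and comes back at 16, and it makes the two bonds one after the other with their positions fixed by a bromide and a triflate.
- O-Triflation of 6 (Tf2O, pyridine, CH2Cl2) gives 3,4-bis(benzyloxy)-6-bromo-2-methoxyphenyl trifluoromethanesulfonate F1.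
- Palladium-catalysed alpha-arylation of enol silane 13 at the C–Br bond (Pd2(dba)3, P(t-Bu)3, Bu3SnF, toluene) uses a ligand that prefers bromide to triflate. It forms C4–C4a and gives the aryl ketone F2.
- An intramolecular reductive Heck cyclisation of the aryl triflate onto the enone carbon C1 (Pd(OAc)2, dppp, HCO2Na, DMF) then forms C8a–C1 and delivers 16.

Risk 2, step 11. Transmetalation may outrun CO insertion and give direct arylation. Oxidative addition at the tetrasubstituted triflate may be slow. Hot base with palladium may also dehydrogenate the ring to the naphthalene. The fallback sets out from 17 and comes back at 19, reverses the polarity and needs neither CO nor base.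
- Stannylation of 17 (Me3SnSnMe3, LiCl, Pd(PPh3)4, THF, 60 °C) gives the C3 trimethylstannyl enone F3.
- A Stille acylation with commercial 4-(benzyloxy)benzoyl chloride (Pd2(dba)3, P(2-furyl)3, THF, 50 °C) then gives 19.

Risk 3, step 12. Protonation may return to C4, may show poor facial selectivity at C2, or the cis product may epimerise while base is still present during the quench. The fallback sets out from 19 and comes back at 21, and it separates enolate formation from protonation.
- Dienolate 20 is trapped with Me3SiCl to give the trimethylsilyl dienol ether F4, which is isolated.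
- F4 is then protonated at C2 under base-free conditions with the SnCl4 complex of 2,2'-biphenol (a Lewis acid-assisted Brønsted acid) in toluene at −78 °C. Under these conditions no enolate remains that could equilibrate the new centre.

Further compounds
F1 | step 9 | 3,4-bis(benzyloxy)-6-bromo-2-methoxyphenyl trifluoromethanesulfonate | COc1c(OS(=O)(=O)C(F)(F)F)c(Br)cc(OCc2ccccc2)c1OCc1ccccc1
F2 | step 9 | (Z)-2-{3-[4-(benzyloxy)benzoyl]-4-[3,4-bis(benzyloxy)-2-methoxyphenyl]-2-oxobut-3-en-1-yl}-4,5-bis(benzyloxy)-6-methoxyphenyl trifluoromethanesulfonate | COc1c(OS(=O)(=O)C(F)(F)F)c(CC(=O)/C(C(=O)c2ccc(OCc3ccccc3)cc2)=C/c2ccc(OCc3ccccc3)c(OCc3ccccc3)c2OC)cc(OCc2ccccc2)c1OCc1ccccc1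
F3 | step 11 | racemic {6,7-bis(benzyloxy)-1-[3,4-bis(benzyloxy)-2-methoxyphenyl]-8-methoxy-3-(trimethylstannyl)-1,4-dihydronaphthalen-2-yl}[4-(benzyloxy)phenyl]methanone | COc1c(OCc2ccccc2)c(OCc2ccccc2)cc2c1C(c1ccc(OCc3ccccc3)c(OCc3ccccc3)c1OC)C(C(=O)c1ccc(OCc3ccccc3)cc1)=C([Sn](C)(C)C)C2
F4 | step 12 | racemic trimethylsilyl dienol ether of 19 (exocyclic enol silane at C2, C3=C4 alkene) | COc1c(OCc2ccccc2)c(OCc2ccccc2)cc2c1C(c1ccc(OCc3ccccc3)c(OCc3ccccc3)c1OC)C(=C(O[Si](C)(C)C)c1ccc(OCc3ccccc3)cc1)C(C(=O)c1ccc(OCc3ccccc3)cc1)=C2
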